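Ring B is cut between C5 and C6 and traced back to a squaric-ester-derived 4-alkenylcyclobutenone: O8 and O8a sit on neighbouring carbons and the prenyl-bearing C5 lies para to C8, so ring B can be raised as a 1,2,4-trioxygenated benzene whose C5 oxygen is later exchanged for carbon. One thermal operation opens the four-membered ring to a dienylketene and closes ring B, bringing in ring A with its three-carbon tether and leaving three distinguishable oxygens (free C5–OH, C8–OMOM, C8a–OBn). The precursor is a racemic 3-benzyloxy-4-(methoxymethoxy)cyclobut-2-enone whose C4 carries an (E)-pent-1-enyl chain ending in the MOM-protected 2-methoxyphenyl ring A.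

Key step: step 9

Remark on the chemistry: O8 is carried as a methoxymethyl ether and O8a as a benzyl ether. A silyl group on O8 could shift to the neighbouring O8a once that phenol is deprotonated and would misdirect the pyran annulation towards C7; an acetal cannot shift. Dibenzyl squarate 2 and iodide 8 are each made in one step, on the assumption that they cannot be bought. Ar = 2-methoxy-4-(methoxymethoxy)phenyl; locants C4a to C8a are those of the final chromene.

Step 1
Reactants: 1 squaric acid
Product: 2 dibenzyl squarate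
Conditions: BnOH (5 equiv), PhMe, reflux, Dean–Stark
Reagents that add atoms: benzyl alcohol, OCc1ccccc1
Why: Self-catalysed Fischer esterification of the strongly acidic vinylogous diacid, driven by azeotropic removal of water, is the standard entry to dialkyl squarates.

Step 2
Reactants: 2 dibenzyl squarate
Product: 4 3-(benzyloxy)cyclobut-3-ene-1,2-dione (benzyl semisquarate), via hydroxycyclobutenone 3 (not isolated)
Conditions: LiAlH(OtBu)3 (1.05 equiv), THF, −78 → −20 °C; then conc. HCl (cat.), CH2Cl2, rt (crude carbinol)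
Reagents that add atoms: water, O
Why: Bulky-hydride 1,2-reduction of one vinylogous ester carbonyl, then acid-induced ionisation of the carbinol and hydrolysis of the alkoxy-stabilised cation with loss of benzyl alcohol, is the established reduction–hydrolysis route to semisquaric esters.

Step 3
Reactants: 5 4-bromo-3-methoxyphenol
Product: 6 1-bromo-2-methoxy-4-(methoxymethoxy)benzene
Conditions: MOMCl, iPr2NEt, CH2Cl2, 0 °C → rt
Reagents that add atoms: chloromethyl methyl ether, COCCl
Why: Williamson-type O-alkylation of the phenol gives an acetal that tolerates organometallics, carbonate base and hydride.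

Step 4
Reactants: 7 (5-chloropent-1-yn-1-yl)trimethylsilane
Product: 8 (5-iodopent-1-yn-1-yl)trimethylsilane
Conditions: NaI, acetone, reflux
Reagents that add atoms: sodium iodide, [Na+].[I-]
Why: Finkelstein halide exchange at the primary chloride is driven by precipitation of NaCl.

Step 5
Reactants: 8 (5-iodopent-1-yn-1-yl)trimethylsilane; 6 1-bromo-2-methoxy-4-(methoxymethoxy)benzene
Product: 10 [5-Ar-pent-1-yn-1-yl]trimethylsilane, via alkylzinc iodide 9 (not isolated)
Conditions: Zn, LiCl, THF, 40 °C; then 6, Pd(OAc)2 (2 mol %), SPhos (4 mol %), THF, 50 °C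
Reagents that add atoms: none
Why: Negishi coupling, in which the primary alkylzinc leaves the silyl alkyne alone and the SPhos-ligated palladium catalyst couples the electron-rich ortho-methoxy aryl bromide faster than β-hydride elimination.

Step 6
Reactants: 10 [5-Ar-pent-1-yn-1-yl]trimethylsilane
Product: 11 2-methoxy-4-(methoxymethoxy)-1-(pent-4-yn-1-yl)benzene
Conditions: K2CO3, MeOH, rt
Reagents that add atoms: none
Why: Carbonate-promoted methanolysis of the alkynyl C–Si bond (protodesilylation) leaves the MOM and methyl ethers untouched.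

Step 7
Reactants: 11 2-methoxy-4-(methoxymethoxy)-1-(pent-4-yn-1-yl)benzene
Product: 13 1-[(E)-5-iodopent-4-en-1-yl]-2-methoxy-4-(methoxymethoxy)benzene, via alkenylzirconocene 12 (not isolated)
Conditions: Cp2Zr(H)Cl, THF, rt; then I2, 0 °C
Reagents that add atoms: iodine, [I][I]
Why: Hydrozirconation adds Zr–H syn and anti-Markovnikov across the terminal alkyne, and iodinolysis of the C–Zr bond with retention fixes the (E)-alkenyl iodide.

Step 8
Reactants: 13 1-[(E)-5-iodopent-4-en-1-yl]-2-methoxy-4-(methoxymethoxy)benzene; 4 3-(benzyloxy)cyclobut-3-ene-1,2-dione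
Product: 16 3-(benzyloxy)-4-(methoxymethoxy)-4-[(E)-5-Ar-pent-1-en-1-yl]cyclobut-2-en-1-one (racemic), via alkenyllithium 14 (not isolated), via lithium alkoxide 15 (not isolated)
Conditions: t-BuLi (2.0 equiv), Et2O, −78 °C; then 4, THF, −78 °C; then MOMCl, −78 → 0 °C
Reagents that add atoms: chloromethyl methyl ether, COCCl
Why: Lithium–iodine exchange with retention of geometry, 1,2-addition to the more electrophilic carbonyl of 4 (the one next to the benzyloxy carbon, not the vinylogous ester carbonyl) and O-alkylation of the tertiary lithium alkoxide by the very reactive MOMCl; the quaternary centre forms as a racemate and is destroyed in step 9.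

Step 9
Reactants: 16 3-(benzyloxy)-4-(methoxymethoxy)-4-[(E)-5-Ar-pent-1-en-1-yl]cyclobut-2-en-1-one
Product: 19 5-(benzyloxy)-4-(methoxymethoxy)-2-(3-Ar-propyl)phenol, via dienylketene 17 (not isolated), via cyclohexadienone 18 (not isolated)
Conditions: PhMe (0.02 M, degassed), 110 °C
Reagents that add atoms: none
Why: Thermal conrotatory four-electron opening of the C1–C4 bond of the cyclobutenone gives dienylketene 17, whose ketene carbon (future C5) is joined to the alkene terminus (future C6) by a disrotatory six-electron electrocyclisation to give dienone 18, and enolisation then gives phenol 19. The closest known reaction type is the Moore ring expansion of 4-alkenyl-4-oxycyclobutenones made from squaric esters. Ring B is closed as a six-membered carbocycle by 6π electrocyclic closure of the (Z)-configured ketene–diene, with one new C–C bond. The only new stereocentre (C6 of 18) is transient and is erased on aromatisation, so none has to be controlled. The step needs torquoselective opening with the alkenyl group turning inward, towards the ketene, which the π-donor methoxymethoxy group on the same carbon secures by turning outward. The oxygen pattern (free C5–OH, C8–OMOM, C8a–OBn) follows from the earlier addition to the carbonyl next to the benzyloxy carbon.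

Step 10
Reactants: 19 5-(benzyloxy)-4-(methoxymethoxy)-2-(3-Ar-propyl)phenol
Product: 20 5-(benzyloxy)-4-(methoxymethoxy)-2-(3-Ar-propyl)phenyl trifluoromethanesulfonate
Conditions: PhNTf2, Et3N, DMAP (cat.), CH2Cl2, rt
Reagents that add atoms: N-phenylbis(trifluoromethanesulfonimide), O=S(=O)(N(c1ccccc1)S(=O)(=O)C(F)(F)F)C(F)(F)F
Why: Sulfonylation of the only free phenol by triflyl transfer under mild base leaves both acetals intact.

Step 11
Reactants: 20 5-(benzyloxy)-4-(methoxymethoxy)-2-(3-Ar-propyl)phenyl trifluoromethanesulfonate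
Product: 21 5-hydroxy-4-(methoxymethoxy)-2-(3-Ar-propyl)phenyl trifluoromethanesulfonate
Conditions: H2 (1 atm), Pd/C (10 wt%), EtOAc, rt
Reagents that add atoms: none
Why: Hydrogenolysis of the benzyl aryl ether; the molecule holds no alkene at this stage, and aryl triflates and MOM ethers are inert to neutral hydrogenation.

Step 12
Reactants: 21 5-hydroxy-4-(methoxymethoxy)-2-(3-Ar-propyl)phenyl trifluoromethanesulfonate; 22 3-chloro-3-methylbut-1-yne
Product: 23 4-(methoxymethoxy)-5-[(2-methylbut-3-yn-2-yl)oxy]-2-(3-Ar-propyl)phenyl trifluoromethanesulfonate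
Conditions: DBU, CuCl2 (1 mol %), MeCN, 0 °C
Reagents that add atoms: none
Why: Copper-catalysed propargylic substitution O-alkylates the phenol with the tertiary propargylic chloride at 0 °C, and since the neighbouring O8 acetal cannot migrate the ether forms only on O8a.

Step 13
Reactants: 23 4-(methoxymethoxy)-5-[(2-methylbut-3-yn-2-yl)oxy]-2-(3-Ar-propyl)phenyl trifluoromethanesulfonate
Product: 26 8-(methoxymethoxy)-2,2-dimethyl-6-(3-Ar-propyl)-2H-chromen-5-yl trifluoromethanesulfonate, via allenylphenol 24 (not isolated), via quinone methide 25 (not isolated)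
Conditions: o-xylene, 140 °C
Reagents that add atoms: none
Why: Aromatic propargyl Claisen rearrangement to C4a, the only free position ortho to O8a, then enolisation, 1,5-hydrogen shift and oxa-6π electrocyclisation of the ortho-quinone methide build the 2,2-dimethyl-2H-chromene.

Step 14
Reactants: 26 8-(methoxymethoxy)-2,2-dimethyl-6-(3-Ar-propyl)-2H-chromen-5-yl trifluoromethanesulfonate; 27 tributyl(3-methylbut-2-en-1-yl)stannane
Product: 28 8-(methoxymethoxy)-2,2-dimethyl-5-(3-methylbut-2-en-1-yl)-6-(3-Ar-propyl)-2H-chromene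
Conditions: Pd(PPh3)4 (10 mol %), LiCl (3 equiv), DMF, 100 °C
Reagents that add atoms: none
Why: Stille coupling of the aryl triflate, with chloride-assisted oxidative addition, transmetalation and reductive elimination at the less substituted allyl terminus, should place the linear prenyl group on C5.

Step 15
Reactants: 28 8-(methoxymethoxy)-2,2-dimethyl-5-(3-methylbut-2-en-1-yl)-6-(3-Ar-propyl)-2H-chromene
Product: 29 Kazinol N, 6-[3-(4-hydroxy-2-methoxyphenyl)propyl]-2,2-dimethyl-5-(3-methylbut-2-en-1-yl)-2H-chromen-8-ol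
Conditions: HCl (1 M), MeOH, 40 °C
Reagents that add atoms: none
Why: Acid-catalysed acetal exchange with methanol removes both MOM groups under mild conditions that the chromene alkene and the prenyl group (no ortho hydroxyl to cyclise onto) should tolerate.

Compound list

1 | squaric acid (3,4-dihydroxycyclobut-3-ene-1,2-dione) | O=C1C(O)=C(O)C1=O | starting material
2 | dibenzyl squarate (3,4-bis(benzyloxy)cyclobut-3-ene-1,2-dione) | O=C1C(=O)C(OCc2ccccc2)=C1OCc1ccccc1 | intermediate
3 | 2,3-bis(benzyloxy)-4-hydroxycyclobut-2-en-1-one (racemic; not isolated) | O=C1C(OCc2ccccc2)=C(OCc2ccccc2)C1O | intermediate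
4 | 3-(benzyloxy)cyclobut-3-ene-1,2-dione (benzyl semisquarate) | O=C1C=C(OCc2ccccc2)C1=O | intermediate
5 | 4-bromo-3-methoxyphenol | COc1cc(O)ccc1Br | starting material
6 | 1-bromo-2-methoxy-4-(methoxymethoxy)benzene | COCOc1ccc(Br)c(OC)c1 | intermediate
7 | (5-chloropent-1-yn-1-yl)trimethylsilane | C[Si](C)(C)C#CCCCCl | starting material
8 | (5-iodopent-1-yn-1-yl)trimethylsilane | C[Si](C)(C)C#CCCCI | intermediate
9 | [5-(trimethylsilyl)pent-4-yn-1-yl]zinc iodide (not isolated) | C[Si](C)(C)C#CCCC[Zn]I | intermediate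
10 | {5-[2-methoxy-4-(methoxymethoxy)phenyl]pent-1-yn-1-yl}trimethylsilane | COCOc1ccc(CCCC#C[Si](C)(C)C)c(OC)c1 | intermediate
11 | 2-methoxy-4-(methoxymethoxy)-1-(pent-4-yn-1-yl)benzene | COCOc1ccc(CCCC#C)c(OC)c1 | intermediate
12 | chlorobis(cyclopentadienyl){(E)-5-[2-methoxy-4-(methoxymethoxy)phenyl]pent-1-en-1-yl}zirconium (not isolated) | Cl[Zr](/C=C/CCCc1ccc(OCOC)cc1OC)(C1C=CC=C1)C1C=CC=C1 | intermediate
13 | 1-[(E)-5-iodopent-4-en-1-yl]-2-methoxy-4-(methoxymethoxy)benzene | COCOc1ccc(CCC/C=C/I)c(OC)c1 | intermediate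
14 | (E)-5-[2-methoxy-4-(methoxymethoxy)phenyl]pent-1-en-1-yllithium (not isolated) | [Li]/C=C/CCCc1ccc(OCOC)cc1OC | intermediate
15 | lithium 2-(benzyloxy)-1-{(E)-5-[2-methoxy-4-(methoxymethoxy)phenyl]pent-1-en-1-yl}-4-oxocyclobut-2-en-1-olate (racemic; not isolated) | [Li]OC1(/C=C/CCCc2ccc(OCOC)cc2OC)C(=O)C=C1OCc1ccccc1 | intermediate
16 | 3-(benzyloxy)-4-(methoxymethoxy)-4-{(E)-5-[2-methoxy-4-(methoxymethoxy)phenyl]pent-1-en-1-yl}cyclobut-2-en-1-one (racemic) | O=C1C=C(OCc2ccccc2)C1(OCOC)/C=C/CCCc1ccc(OCOC)cc1OC | intermediate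
17 | (3Z,5E)-3-(benzyloxy)-4-(methoxymethoxy)-9-[2-methoxy-4-(methoxymethoxy)phenyl]nona-1,3,5-trien-1-one (dienylketene; not isolated) | O=C=C/C(OCc1ccccc1)=C(/OCOC)\C=C\CCCc1ccc(OCOC)cc1OC | intermediate
18 | 3-(benzyloxy)-4-(methoxymethoxy)-6-{3-[2-methoxy-4-(methoxymethoxy)phenyl]propyl}cyclohexa-2,4-dien-1-one (racemic; not isolated) | O=C1C=C(OCc2ccccc2)C(OCOC)=CC1CCCc1ccc(OCOC)cc1OC | intermediate
19 | 5-(benzyloxy)-4-(methoxymethoxy)-2-{3-[2-methoxy-4-(methoxymethoxy)phenyl]propyl}phenol | Oc1cc(OCc2ccccc2)c(OCOC)cc1CCCc1ccc(OCOC)cc1OC | intermediate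
20 | 5-(benzyloxy)-4-(methoxymethoxy)-2-{3-[2-methoxy-4-(methoxymethoxy)phenyl]propyl}phenyl trifluoromethanesulfonate | O=S(=O)(Oc1cc(OCc2ccccc2)c(OCOC)cc1CCCc1ccc(OCOC)cc1OC)C(F)(F)F | intermediate
21 | 5-hydroxy-4-(methoxymethoxy)-2-{3-[2-methoxy-4-(methoxymethoxy)phenyl]propyl}phenyl trifluoromethanesulfonate | O=S(=O)(Oc1cc(O)c(OCOC)cc1CCCc1ccc(OCOC)cc1OC)C(F)(F)F | intermediate
22 | 3-chloro-3-methylbut-1-yne | CC(C)(Cl)C#C | starting material
23 | 4-(methoxymethoxy)-5-[(2-methylbut-3-yn-2-yl)oxy]-2-{3-[2-methoxy-4-(methoxymethoxy)phenyl]propyl}phenyl trifluoromethanesulfonate | O=S(=O)(Oc1cc(OC(C)(C)C#C)c(OCOC)cc1CCCc1ccc(OCOC)cc1OC)C(F)(F)F | intermediate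
24 | 3-hydroxy-4-(methoxymethoxy)-2-(3-methylbuta-1,2-dien-1-yl)-6-{3-[2-methoxy-4-(methoxymethoxy)phenyl]propyl}phenyl trifluoromethanesulfonate (allenylphenol; not isolated) | O=S(=O)(Oc1c(C=C=C(C)C)c(O)c(OCOC)cc1CCCc1ccc(OCOC)cc1OC)C(F)(F)F | intermediate
25 | (6Z)-4-(methoxymethoxy)-6-(3-methylbut-2-en-1-ylidene)-5-oxo-2-{3-[2-methoxy-4-(methoxymethoxy)phenyl]propyl}cyclohexa-1,3-dien-1-yl trifluoromethanesulfonate (ortho-quinone methide; not isolated) | CC(C)=C/C=C1\C(=O)C(OCOC)=CC(CCCc2ccc(OCOC)cc2OC)=C1OS(=O)(=O)C(F)(F)F | intermediate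
26 | 8-(methoxymethoxy)-2,2-dimethyl-6-{3-[2-methoxy-4-(methoxymethoxy)phenyl]propyl}-2H-chromen-5-yl trifluoromethanesulfonate | CC1(C)C=Cc2c(OS(=O)(=O)C(F)(F)F)c(CCCc3ccc(OCOC)cc3OC)cc(OCOC)c2O1 | intermediate
27 | tributyl(3-methylbut-2-en-1-yl)stannane | CCCC[Sn](CCCC)(CCCC)CC=C(C)C | starting material
28 | 8-(methoxymethoxy)-2,2-dimethyl-5-(3-methylbut-2-en-1-yl)-6-{3-[2-methoxy-4-(methoxymethoxy)phenyl]propyl}-2H-chromene | CC(C)=CCc1c(CCCc2ccc(OCOC)cc2OC)cc(OCOC)c2OC(C)(C)C=Cc12 | intermediate
29 | Kazinol N, 6-[3-(4-hydroxy-2-methoxyphenyl)propyl]-2,2-dimethyl-5-(3-methylbut-2-en-1-yl)-2H-chromen-8-ol | COc1cc(O)ccc1CCCc1cc(O)c2c(c1CC=C(C)C)C=CC(C)(C)O2 | target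

Total step count: 15. Longest linear sequence: 12 steps (steps 3 and 5 to 15 from 5; the branch from 7 through step 4 is equally long).

Steps most likely to fail

Step 9. The transient dienylketene may be consumed by dimerisation or by adventitious nucleophiles before it closes. Ring opening of the acetal-capped substrate may also be less cleanly outward-selective at oxygen than for the silyl-capped substrates on which this ring expansion is best established, so that a ketene geometry unable to cyclise builds up and decomposes. The fallback sets out from 13 and 4. The lithium alkoxide 15 would be capped with TBSOTf (−78 → 0 °C) instead of MOMCl to give 3-(benzyloxy)-4-[(tert-butyldimethylsilyl)oxy]-4-[(E)-5-Ar-pent-1-en-1-yl]cyclobut-2-en-1-one F1. Its thermolysis (PhMe, 110 °C) should give 5-(benzyloxy)-4-[(tert-butyldimethylsilyl)oxy]-2-(3-Ar-propyl)phenol F2. Triflation (PhNTf2, Et3N) would give 5-(benzyloxy)-4-[(tert-butyldimethylsilyl)oxy]-2-(3-Ar-propyl)phenyl trifluoromethanesulfonate F3. Desilylation (Bu4NF buffered with AcOH, THF, 0 °C; O8a is still a benzyl ether, so the silyl group has nowhere to go) would give 5-(benzyloxy)-4-hydroxy-2-(3-Ar-propyl)phenyl trifluoromethanesulfonate F4. Etherification (MOMCl, iPr2NEt, CH2Cl2) then returns to the route at 20.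

Step 14. Oxidative addition into a triflate flanked by two ortho substituents may be slow, so that protodestannylation and reduction of the triflate compete. The allyl transfer may also occur with allylic transposition, forming the C–C bond at the tertiary terminus of the prenyl unit. The fallback sets out from 26: Stille coupling with allyltributylstannane (Pd(PPh3)4, LiCl, DMF, 90 °C), whose small symmetric allyl group cannot transpose, should give 5-allyl-8-(methoxymethoxy)-2,2-dimethyl-6-(3-Ar-propyl)-2H-chromene F5. Cross-metathesis with excess 2-methylbut-2-ene (second-generation Grubbs catalyst, CH2Cl2, 40 °C), in which the hindered cyclic chromene alkene is expected to stay inert, returns to the route at 28.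

Step 8. O-Alkylation of the crowded tertiary lithium alkoxide may stay incomplete, or the alkoxide may fragment by ring opening while the mixture is warmed to drive the alkylation. The fallback sets out from 13 and 4: the adduct would be quenched at −78 °C with aqueous NH4Cl and isolated as the carbinol 3-(benzyloxy)-4-hydroxy-4-[(E)-5-Ar-pent-1-en-1-yl]cyclobut-2-en-1-one F6. This is then etherified as the neutral alcohol (MOMCl, iPr2NEt, Bu4NI cat., CH2Cl2, rt) and rejoins the route at 16.

Further compounds

F1 | step 9 | 3-(benzyloxy)-4-[(tert-butyldimethylsilyl)oxy]-4-{(E)-5-[2-methoxy-4-(methoxymethoxy)phenyl]pent-1-en-1-yl}cyclobut-2-en-1-one (racemic) | O=C1C=C(OCc2ccccc2)C1(O[Si](C)(C)C(C)(C)C)/C=C/CCCc1ccc(OCOC)cc1OC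
F2 | step 9 | 5-(benzyloxy)-4-[(tert-butyldimethylsilyl)oxy]-2-{3-[2-methoxy-4-(methoxymethoxy)phenyl]propyl}phenol | Oc1cc(OCc2ccccc2)c(O[Si](C)(C)C(C)(C)C)cc1CCCc1ccc(OCOC)cc1OC
F3 | step 9 | 5-(benzyloxy)-4-[(tert-butyldimethylsilyl)oxy]-2-{3-[2-methoxy-4-(methoxymethoxy)phenyl]propyl}phenyl trifluoromethanesulfonate | O=S(=O)(Oc1cc(OCc2ccccc2)c(O[Si](C)(C)C(C)(C)C)cc1CCCc1ccc(OCOC)cc1OC)C(F)(F)F
F4 | step 9 | 5-(benzyloxy)-4-hydroxy-2-{3-[2-methoxy-4-(methoxymethoxy)phenyl]propyl}phenyl trifluoromethanesulfonate | O=S(=O)(Oc1cc(OCc2ccccc2)c(O)cc1CCCc1ccc(OCOC)cc1OC)C(F)(F)F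
F5 | step 14 | 5-allyl-8-(methoxymethoxy)-2,2-dimethyl-6-{3-[2-methoxy-4-(methoxymethoxy)phenyl]propyl}-2H-chromene | C=CCc1c(CCCc2ccc(OCOC)cc2OC)cc(OCOC)c2OC(C)(C)C=Cc12
F6 | step 8 | 3-(benzyloxy)-4-hydroxy-4-{(E)-5-[2-methoxy-4-(methoxymethoxy)phenyl]pent-1-en-1-yl}cyclobut-2-en-1-one (racemic) | O=C1C=C(OCc2ccccc2)C1(O)/C=C/CCCc1ccc(OCOC)cc1OC
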